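The depside is cut at the aryl ester oxygen on C4, and the plan rests on assembling hexasubstituted ring B in one operation. Its C4–C5–C6 segment (hydroxyl, methyl, methoxy) is read as a ketene carbonyl carbon joined to both carbons of 1-methoxypropyne. C1–C2–C3, carrying the ester and two methyls, come from a tigloyl-derived vinylketene. Irradiating an acyclic α-diazo-β-keto ester that bears the (E)-but-2-en-2-yl group together with the ynol ether should give the phenol with all six substituents placed and only the C4 oxygen free. Since ring B then has no C–H, ring A can be formylated at C3' and C5' after coupling.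

Key step: step 4

Remark: ring B is numbered C1 (CO2CH3), C2 and C3 (methyl), C4 (ester oxygen), C5 (methyl), C6 (methoxy); ring A is numbered C1' (acyl carbon attached), C2' (OH), C3' (CHO), C4' (OH), C5' (CHO), C6' (CH3). The target has no stereocentre, and the (E)-alkene of the tigloyl unit disappears on aromatisation.

Step 1
Reactants: 1 tiglic acid [(E)-2-methylbut-2-enoic acid]; 2 potassium methyl malonate
Product: 4 methyl (E)-4-methyl-3-oxohex-4-enoate, via tigloyl imidazolide 3 (not isolated)
Conditions: 1,1'-carbonyldiimidazole (CDI), THF, rt; then 2, MgCl2, Et3N, MeCN/THF, rt to 40 °C; aq. HCl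
Reagents that add atoms: none
Why: Masamune–Brooks C-acylation, in which the magnesium-chelated enolate of the malonate half-ester attacks the acyl imidazolide and the adduct loses CO2, runs near neutrality, so the hindered trisubstituted (E)-alkene should neither isomerise nor suffer conjugate addition.

Step 2
Reactants: 4 methyl (E)-4-methyl-3-oxohex-4-enoate
Product: 5 methyl (E)-2-diazo-4-methyl-3-oxohex-4-enoate
Conditions: 4-acetamidobenzenesulfonyl azide (p-ABSA), Et3N, MeCN, 0 °C to rt
Reagents that add atoms: 4-acetamidobenzenesulfonyl azide, CC(=O)Nc1ccc(cc1)S(=O)(=O)N=[N+]=[N-]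
Why: Regitz diazo transfer to a methylene group activated by a ketone and an ester needs only an amine base, and no other position of 4 is acidic enough to engage the sulfonyl azide.

Step 3
Reactants: 6 chloroacetaldehyde dimethyl acetal
Product: 8 1-methoxyprop-1-yne, via sodium methoxyacetylide 7 (not isolated)
Conditions: NaNH2 (3 equiv), liq. NH3, −33 °C; MeI, −33 °C; cold brine, distillation
Reagents that add atoms: iodomethane, CI
Why: Twofold base-induced elimination (methanol, then HCl) and deprotonation by sodium amide give the alkoxyacetylide, whose C-alkylation in liquid ammonia is the standard entry to 1-alkoxyalk-1-ynes, and a methyl ynol ether cannot fragment by retro-ene loss of an alkene during the later heating.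

Step 4
Reactants: 5 methyl (E)-2-diazo-4-methyl-3-oxohex-4-enoate; 8 1-methoxyprop-1-yne
Product: 13 methyl 4-hydroxy-2-methoxy-3,5,6-trimethylbenzoate, via vinylketene 9 (not isolated), via vinylcyclobutenone 10 (not isolated), via dienylketene 11 (not isolated), via cyclohexadienone 12 (not isolated)
Conditions: 8 (2.5 equiv), hν (254 nm, low-pressure Hg lamps, quartz), degassed ClCH2CH2Cl, rt; then 80 °C
Reagents that add atoms: none
Why: This is the Danheiser benzannulation in its photochemical Wolff variant, run here with a diazo keto ester in place of a simple diazo ketone: excitation expels N2 and the alkenyl group, which migrates far better than the ester methoxy group, shifts to give vinylketene 9. The nucleophilic methyl-bearing carbon of ynol ether 8 bonds to the ketene carbonyl carbon (C4–C5) and the oxygen-bearing carbon closes onto the ketene α-carbon (C6–C1), so the matched polarity of the two partners fixes the regiochemistry of the (2+2) cycloaddition that forms the four-membered ring of 10. Reversible 4π electrocyclic opening of 10 breaks the original C4–C1 bond, and only isomer 11, with the butenyl group cis to the ketene arm, can react further, so the equilibrium is drained through it. Ring B closes by thermal disrotatory 6π electrocyclisation of 11 (C3–C4, with the hydrogen of the (E)-alkene terminus pointing inward), and dienone 12 enolises irreversibly to phenol 13. No stereocentre survives, since the quaternary carbon of 10 and the C3 carbon of 12 form as racemates and are erased on aromatisation. The selectivity required is periselectivity, meaning (2+2) addition across the ketene C=C rather than hetero-(4+2) addition through the ester C=O or dipolar addition of the diazo group, and it is supported by the weakly nucleophilic ester oxygen, the excess of 8 and a low stationary ketene concentration.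

Step 5
Reactants: 14 methyl orsellinate (methyl 2,4-dihydroxy-6-methylbenzoate)
Product: 15 methyl 2,4-bis(benzyloxy)-6-methylbenzoate
Conditions: BnBr, K2CO3, DMF, 60 °C
Reagents that add atoms: benzyl bromide, BrCc1ccccc1
Why: Williamson etherification in warm DMF with excess base should alkylate both the free C4' hydroxyl and the hydrogen-bonded C2' hydroxyl.

Step 6
Reactants: 15 methyl 2,4-bis(benzyloxy)-6-methylbenzoate
Product: 16 2,4-bis(benzyloxy)-6-methylbenzoic acid
Conditions: KOH, DMSO/H2O, 100 °C; then aq. HCl
Reagents that add atoms: potassium hydroxide, [K+].[OH-]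
Why: Saponification of a di-ortho-substituted benzoate needs poorly solvated hydroxide in hot aqueous DMSO, and benzyl aryl ethers tolerate these conditions.

Step 7
Reactants: 16 2,4-bis(benzyloxy)-6-methylbenzoic acid; 13 methyl 4-hydroxy-2-methoxy-3,5,6-trimethylbenzoate
Product: 18 3-methoxy-4-(methoxycarbonyl)-2,5,6-trimethylphenyl 2,4-bis(benzyloxy)-6-methylbenzoate, via aroyl trifluoroacetate 17 (not isolated)
Conditions: (CF3CO)2O, toluene, rt
Reagents that add atoms: none
Why: In this mixed-anhydride esterification with trifluoroacetic anhydride, the electron-rich di-ortho-substituted aroyl trifluoroacetate ionises towards an acylium ion, a linear electrophile that the flanked C4 hydroxyl, the only nucleophilic site of 13, can reach.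

Step 8
Reactants: 18 3-methoxy-4-(methoxycarbonyl)-2,5,6-trimethylphenyl 2,4-bis(benzyloxy)-6-methylbenzoate
Product: 19 3-methoxy-4-(methoxycarbonyl)-2,5,6-trimethylphenyl 2,4-dihydroxy-6-methylbenzoate
Conditions: H2 (1 atm), Pd/C (10 wt% Pd), EtOAc, rt
Reagents that add atoms: none
Why: Catalytic hydrogenolysis removes the two benzyl aryl ethers, while both esters, the aryl methyl ether and the arenes are inert at atmospheric pressure.

Step 9
Reactants: 19 3-methoxy-4-(methoxycarbonyl)-2,5,6-trimethylphenyl 2,4-dihydroxy-6-methylbenzoate
Product: 21 3-methoxy-4-(methoxycarbonyl)-2,5,6-trimethylphenyl 3,5-diformyl-2,4-dihydroxy-6-methylbenzoate (target), via bis-aldimine 20 (not isolated)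
Conditions: (CH2)6N4 (excess), CF3CO2H, reflux; then aq. HCl, 60 °C
Reagents that add atoms: hexamethylenetetramine, C1N2CN3CN1CN(C2)C3; water, O
Why: In the Duff reaction in trifluoroacetic acid, C3' and C5' each lie ortho to a hydroxyl and are aminomethylated, hydride transfer raises them to the imine level (20, drawn in its simplest N–H form) and water releases the aldehydes, exhaustive formylation of resorcinol and phloroglucinol rings being known because the ring is not yet deactivated by carbonyl groups before hydrolysis, while ring B offers no C–H.

Compound list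
1 | tiglic acid, (E)-2-methylbut-2-enoic acid | C/C=C(\C)C(=O)O | starting material
2 | potassium methyl malonate (potassium 3-methoxy-3-oxopropanoate) | COC(=O)CC(=O)[O-].[K+] | starting material
3 | tigloyl imidazolide, (E)-1-(imidazol-1-yl)-2-methylbut-2-en-1-one | C/C=C(\C)C(=O)n1ccnc1 | intermediate
4 | methyl (E)-4-methyl-3-oxohex-4-enoate | COC(=O)CC(=O)/C(C)=C/C | intermediate
5 | methyl (E)-2-diazo-4-methyl-3-oxohex-4-enoate | COC(=O)C(=[N+]=[N-])C(=O)/C(C)=C/C | intermediate
6 | chloroacetaldehyde dimethyl acetal | COC(CCl)OC | starting material
7 | sodium methoxyacetylide | COC#[C-].[Na+] | intermediate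
8 | 1-methoxyprop-1-yne | CC#COC | intermediate
9 | vinylketene, methyl (E)-3-methyl-2-(oxomethylidene)pent-3-enoate | COC(=O)C(=C=O)/C(C)=C/C | intermediate
10 | vinylcyclobutenone, methyl 1-[(E)-but-2-en-2-yl]-2-methoxy-3-methyl-4-oxocyclobut-2-ene-1-carboxylate (racemic) | COC(=O)C1(/C(C)=C/C)C(OC)=C(C)C1=O | intermediate
11 | dienylketene, methyl (2Z)-2-[(E)-but-2-en-2-yl]-3-methoxy-4-methyl-5-oxopenta-2,4-dienoate | O=C=C(C)/C(OC)=C(\C(C)=C\C)C(=O)OC | intermediate
12 | cyclohexadienone, methyl 6-methoxy-2,3,5-trimethyl-4-oxocyclohexa-1,5-diene-1-carboxylate (racemic) | COC(=O)C1=C(C)C(C)C(=O)C(C)=C1OC | intermediate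
13 | methyl 4-hydroxy-2-methoxy-3,5,6-trimethylbenzoate | COC(=O)c1c(C)c(C)c(O)c(C)c1OC | intermediate
14 | methyl orsellinate, methyl 2,4-dihydroxy-6-methylbenzoate | COC(=O)c1c(C)cc(O)cc1O | starting material
15 | methyl 2,4-bis(benzyloxy)-6-methylbenzoate | COC(=O)c1c(C)cc(OCc2ccccc2)cc1OCc1ccccc1 | intermediate
16 | 2,4-bis(benzyloxy)-6-methylbenzoic acid | Cc1cc(OCc2ccccc2)cc(OCc2ccccc2)c1C(=O)O | intermediate
17 | 2,4-bis(benzyloxy)-6-methylbenzoic trifluoroacetic anhydride | Cc1cc(OCc2ccccc2)cc(OCc2ccccc2)c1C(=O)OC(=O)C(F)(F)F | intermediate
18 | 3-methoxy-4-(methoxycarbonyl)-2,5,6-trimethylphenyl 2,4-bis(benzyloxy)-6-methylbenzoate | COC(=O)c1c(C)c(C)c(OC(=O)c2c(C)cc(OCc3ccccc3)cc2OCc2ccccc2)c(C)c1OC | intermediate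
19 | 3-methoxy-4-(methoxycarbonyl)-2,5,6-trimethylphenyl 2,4-dihydroxy-6-methylbenzoate | COC(=O)c1c(C)c(C)c(OC(=O)c2c(C)cc(O)cc2O)c(C)c1OC | intermediate
20 | 3-methoxy-4-(methoxycarbonyl)-2,5,6-trimethylphenyl 2,4-dihydroxy-3,5-bis(iminomethyl)-6-methylbenzoate | COC(=O)c1c(C)c(C)c(OC(=O)c2c(C)c(C=N)c(O)c(C=N)c2O)c(C)c1OC | intermediate
21 | 3-methoxy-4-(methoxycarbonyl)-2,5,6-trimethylphenyl 3,5-diformyl-2,4-dihydroxy-6-methylbenzoate | COC(=O)c1c(C)c(C)c(OC(=O)c2c(C)c(C=O)c(O)c(C=O)c2O)c(C)c1OC | target

Total step count: 9.
Longest linear sequence: 6 steps (1, 2, 4, 7, 8, 9).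

Steps most likely to fail

Risk 1, step 4. The ketene carries an acceptor, so the dipolar intermediate of the (2+2) addition lives longer than usual and may close through the ester oxygen instead of carbon.
- Inward rotation of the ester during the 4π opening may divert material by oxa-6π closure.
- Photochemical E/Z scrambling of the alkene would open a 1,5-hydrogen shift.
- The phenol may intercept the ketene as it forms.

The fallback gives up the annulation and builds ring B by substitution on a preformed arene, using known reactions only. It sets out from 14. A double Mannich reaction (aq. CH2O, morpholine, EtOH, reflux) at the two free ring positions should give methyl 2,4-dihydroxy-6-methyl-3,5-bis(morpholin-4-ylmethyl)benzoate F1. Hydrogenolysis of both benzylic C–N bonds (H2, Pd/C, AcOH, 60 °C) then gives methyl 2,4-dihydroxy-3,5,6-trimethylbenzoate F2. Its non-chelated C4 hydroxyl is acylated selectively with 16 under the conditions of step 7, giving 3-hydroxy-4-(methoxycarbonyl)-2,5,6-trimethylphenyl 2,4-bis(benzyloxy)-6-methylbenzoate F3. O-methylation of the remaining chelated hydroxyl (MeI, K2CO3, DMF) comes back to the route at 18.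

Risk 2, step 9. Formylation may stall after the first position, ring A units may become methylene-bridged, and the long heating in acid that the second formylation needs may cleave the depside ester.

The fallback reverses the order of events, so the forcing formylation falls on the cheap monomer, which has no depside bond to lose. It sets out from 14. Exhaustive Duff formylation ((CH2)6N4, CF3CO2H, 100 °C, sealed vessel; aq. HCl) should give methyl 3,5-diformyl-2,4-dihydroxy-6-methylbenzoate F4. Acyl–oxygen cleavage of the hindered ester in cold concentrated H2SO4 gives 3,5-diformyl-2,4-dihydroxy-6-methylbenzoic acid F5, whose hydroxyls are tied up in hydrogen bonds to the formyl groups and should not self-acylate. Carbodiimide coupling of F5 with 13 (N,N'-dicyclohexylcarbodiimide, toluene, rt) arrives directly at 21 and makes steps 5 to 8 unnecessary.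

Risk 3, step 7. Acyl transfer to the doubly flanked hydroxyl may be slow. That would let trifluoroacetylation of the phenol, Friedel–Crafts self-acylation of the electron-rich ring A or acid-induced loss of the ortho benzyl group compete.

The fallback moves the activation from the electrophile to the nucleophile and runs under basic conditions. It sets out from 16, which (COCl)2 and catalytic DMF in CH2Cl2 convert into 2,4-bis(benzyloxy)-6-methylbenzoyl chloride F6. Separately, 13 is deprotonated with NaH in THF to sodium 3-methoxy-4-(methoxycarbonyl)-2,5,6-trimethylphenoxide F7. Combining the two at 0 °C to rt comes back to the route at 18.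

Further compounds
F1 | step 4 | methyl 2,4-dihydroxy-6-methyl-3,5-bis(morpholin-4-ylmethyl)benzoate | COC(=O)c1c(C)c(CN2CCOCC2)c(O)c(CN2CCOCC2)c1O
F2 | step 4 | methyl 2,4-dihydroxy-3,5,6-trimethylbenzoate | COC(=O)c1c(C)c(C)c(O)c(C)c1O
F3 | step 4 | 3-hydroxy-4-(methoxycarbonyl)-2,5,6-trimethylphenyl 2,4-bis(benzyloxy)-6-methylbenzoate | COC(=O)c1c(C)c(C)c(OC(=O)c2c(C)cc(OCc3ccccc3)cc2OCc2ccccc2)c(C)c1O
F4 | step 9 | methyl 3,5-diformyl-2,4-dihydroxy-6-methylbenzoate | COC(=O)c1c(C)c(C=O)c(O)c(C=O)c1O
F5 | step 9 | 3,5-diformyl-2,4-dihydroxy-6-methylbenzoic acid | Cc1c(C=O)c(O)c(C=O)c(O)c1C(=O)O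
F6 | step 7 | 2,4-bis(benzyloxy)-6-methylbenzoyl chloride | Cc1cc(OCc2ccccc2)cc(OCc2ccccc2)c1C(=O)Cl
F7 | step 7 | sodium 3-methoxy-4-(methoxycarbonyl)-2,5,6-trimethylphenoxide | COC(=O)c1c(C)c(C)c([O-])c(C)c1OC.[Na+]
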